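## Retrosynthetic overview

- Last step: hydrogenolysis of two benzyl ethers (the phenol of the syringyl ring and the C3 primary alcohol) reveals the target.
- C2–O aryl ether: the (R)-α-hydroxy ketone is activated as its triflate and displaced by the phenolate of unprotected dihydroconiferyl alcohol; SN2 inversion gives the (S) centre.
- Key C1–C2 bond: the acyl anion of 4-(benzyloxy)-3,5-dimethoxybenzaldehyde (thiamine-bound Breslow enaminol inside benzaldehyde lyase) adds to (benzyloxy)acetaldehyde. Two aldehyde carbons, both normally electrophilic, are joined, and the stereocentre is set (R) in the same step.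
- No ring is formed; both benzene rings are bought with the starting materials.

Assumption: recombinant benzaldehyde lyase from Pseudomonas fluorescens is taken as an accessible catalyst, and 4-(benzyloxy)-3,5-dimethoxybenzaldehyde, (benzyloxy)acetaldehyde and dihydroconiferyl alcohol are bought as such.

## Route

Step 1
Reactants: 1 4-(benzyloxy)-3,5-dimethoxybenzaldehyde; 2 (benzyloxy)acetaldehyde
Product: 4 (2R)-3-(benzyloxy)-1-[4-(benzyloxy)-3,5-dimethoxyphenyl]-2-hydroxypropan-1-one, via thiamine-bound Breslow enaminol 3 (not isolated)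
Conditions: benzaldehyde lyase (cat.), thiamine diphosphate (0.25 mM), MgSO4 (2.5 mM), 50 mM potassium phosphate buffer pH 7.5/DMSO 3:1, 30 °C, 24–48 h; 2 (3 equiv) fed in portions
Reagents that add atoms: none
Why: Enzymatic asymmetric cross-benzoin (acyloin) carboligation: the thiamine ylide converts aromatic aldehyde 1 into the nucleophilic Breslow enaminol 3 (an acyl anion equivalent), which attacks aliphatic aldehyde 2 on the face fixed by the active site, the same sense by which this lyase gives (R)-2-hydroxy-1-aryl ketones from benzaldehydes and acetaldehyde or alkoxyacetaldehydes, so the new centre is set as R.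

Step 2
Reactants: 4 (2R)-3-(benzyloxy)-1-[4-(benzyloxy)-3,5-dimethoxyphenyl]-2-hydroxypropan-1-one; 5 4-(3-hydroxypropyl)-2-methoxyphenol (dihydroconiferyl alcohol)
Product: 8 (2S)-3-(benzyloxy)-1-[4-(benzyloxy)-3,5-dimethoxyphenyl]-2-[4-(3-hydroxypropyl)-2-methoxyphenoxy]propan-1-one, via triflate 6 (not isolated), via potassium phenolate 7 (not isolated)
Conditions: Tf2O (1.05 equiv), 2,6-lutidine (1.2 equiv), CH2Cl2, −78 °C, 30 min; then 7 [from 5 (2.3 equiv) and KOtBu (2.2 equiv), THF, 0 °C; one equivalent neutralises the lutidinium triflate], −78 → −20 °C; AcOH/aq. NH4Cl quench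
Reagents that add atoms: none
Why: O-triflation with retention followed by Williamson-type SN2 etherification of the α-keto triflate, which the adjacent carbonyl accelerates strongly, inverts the centre cleanly (R → S); only the phenol of 5 (pKa about 10) is deprotonated, so its primary alcohol needs no protection, and the weakly basic phenolate/phenol buffer at low temperature does not enolise the product.

Step 3
Reactants: 8 (2S)-3-(benzyloxy)-1-[4-(benzyloxy)-3,5-dimethoxyphenyl]-2-[4-(3-hydroxypropyl)-2-methoxyphenoxy]propan-1-one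
Product: 9 (2S)-3-hydroxy-1-(4-hydroxy-3,5-dimethoxyphenyl)-2-[4-(3-hydroxypropyl)-2-methoxyphenoxy]propan-1-one (CNP0283847.1)
Conditions: H2 (1 atm), 10% Pd/C, EtOAc/EtOH 1:1, rt, stopped at complete debenzylation
Reagents that add atoms: none
Why: Catalytic hydrogenolysis of the aryl benzyl ether and the alkyl benzyl ether under neutral conditions; the electron-rich aryl ketone and the α-aryloxy C–O bond react much more slowly at one atmosphere and room temperature, and no base or acid is present to enolise the (S) centre.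

## Compound list

1 | 4-(benzyloxy)-3,5-dimethoxybenzaldehyde | COc1cc(C=O)cc(OC)c1OCc1ccccc1 | starting material
2 | (benzyloxy)acetaldehyde | O=CCOCc1ccccc1 | starting material
3 | thiamine-diphosphate-bound Breslow enaminol of 1 (2-[aryl(hydroxy)methylidene]thiazoline form of the cofactor, held in the lyase; not isolated) | Cc1ncc(CN2C(C)=C(CCOP(O)(=O)OP(O)(O)=O)SC2=C(O)c2cc(OC)c(OCc3ccccc3)c(OC)c2)c(N)n1 | intermediate
4 | (2R)-3-(benzyloxy)-1-[4-(benzyloxy)-3,5-dimethoxyphenyl]-2-hydroxypropan-1-one | COc1cc(cc(OC)c1OCc1ccccc1)C(=O)[C@H](O)COCc1ccccc1 | intermediate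
5 | 4-(3-hydroxypropyl)-2-methoxyphenol (dihydroconiferyl alcohol) | COc1cc(CCCO)ccc1O | starting material
6 | (2R)-3-(benzyloxy)-1-[4-(benzyloxy)-3,5-dimethoxyphenyl]-1-oxopropan-2-yl trifluoromethanesulfonate (not isolated) | COc1cc(cc(OC)c1OCc1ccccc1)C(=O)[C@H](OS(=O)(=O)C(F)(F)F)COCc1ccccc1 | intermediate
7 | potassium 4-(3-hydroxypropyl)-2-methoxyphenolate (not isolated) | COc1cc(CCCO)ccc1[O-].[K+] | intermediate
8 | (2S)-3-(benzyloxy)-1-[4-(benzyloxy)-3,5-dimethoxyphenyl]-2-[4-(3-hydroxypropyl)-2-methoxyphenoxy]propan-1-one | COc1cc(CCCO)ccc1O[C@@H](COCc1ccccc1)C(=O)c1cc(OC)c(OCc2ccccc2)c(OC)c1 | intermediate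
9 | (2S)-3-hydroxy-1-(4-hydroxy-3,5-dimethoxyphenyl)-2-[4-(3-hydroxypropyl)-2-methoxyphenoxy]propan-1-one | COc1cc(CCCO)ccc1O[C@@H](CO)C(=O)c1cc(OC)c(O)c(OC)c1 | target

## Step count and risks

Total step count: 3. Longest linear sequence: 3 (1 → 4 → 8 → 9).

**Step 1 (highest risk).** The lyase has not been shown to accept this bulky 4-benzyloxy-3,5-dimethoxy donor, and it may use aldehyde 2 as donor instead. The fallback sets out from 1 and comes back to the route at 4, keeping an acyl-anion coupling but as a catalytic asymmetric cross silyl benzoin. Aldehyde 1 is condensed with propane-1,3-dithiol (BF3·OEt2, CH2Cl2, 0 °C) to 2-[4-(benzyloxy)-3,5-dimethoxyphenyl]-1,3-dithiane F1. n-BuLi (THF, −78 °C) gives 2-lithio-2-[4-(benzyloxy)-3,5-dimethoxyphenyl]-1,3-dithiane F2, which is quenched with Et3SiCl to {2-[4-(benzyloxy)-3,5-dimethoxyphenyl]-1,3-dithian-2-yl}triethylsilane F3. PhI(OCOCF3)2 in aqueous MeCN at 0 °C unmasks [4-(benzyloxy)-3,5-dimethoxyphenyl](triethylsilyl)methanone F4. F4 and aldehyde 2 are then joined with the lithium salt of a TADDOL-derived cyclic hydrogen phosphite (10–20 mol %, from the phosphite and n-BuLi, THF, 0 °C). The sequence is phosphite addition, [1,2]-Brook rearrangement to a silyloxy carbanion, addition to 2, 1,4-silyl shift and loss of the phosphite. Using the catalyst enantiomer that delivers the R product gives (2R)-3-(benzyloxy)-1-[4-(benzyloxy)-3,5-dimethoxyphenyl]-2-[(triethylsilyl)oxy]propan-1-one F5. HF·pyridine in THF at 0 °C removes the silyl group and gives 4.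

**Step 2.** The triflate may eliminate to the β-benzyloxy enone, and the α-aryloxy ketone may partly racemise under the phenolate. The fallback sets out from 4 and 5 and comes back to the route at 9, replacing sulfonate displacement by a Mitsunobu etherification. Phenol 5 is treated with NaH (2.1 equiv, THF/DMF, 0 °C) to give disodium 2-methoxy-4-(3-oxidopropyl)phenolate F6. Its more basic alkoxide end is benzylated with BnBr (1.0 equiv), and dilute HCl work-up gives 4-[3-(benzyloxy)propyl]-2-methoxyphenol F7. F7 and hydroxy ketone 4 are coupled with PPh3 and DIAD in toluene at 0 °C, with inversion, to (2S)-3-(benzyloxy)-1-[4-(benzyloxy)-3,5-dimethoxyphenyl]-2-{4-[3-(benzyloxy)propyl]-2-methoxyphenoxy}propan-1-one F8. H2 over 10% Pd/C in EtOAc/EtOH then removes all three benzyl groups and gives 9.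

**Step 3.** The ketone may be over-reduced, or the α-aryloxy C–O bond may be hydrogenolysed. The fallback sets out from 8 and comes back to the route at 9 and makes no new compound (F0). It is a non-reductive Lewis-acid debenzylation with BCl3 (4 equiv) and pentamethylbenzene (6 equiv) in CH2Cl2 at −78 °C. The benzyl cations are trapped by the arene, and a methanol quench frees the alcohols.

Further compounds
F1 | step 1 | 2-[4-(benzyloxy)-3,5-dimethoxyphenyl]-1,3-dithiane | COc1cc(cc(OC)c1OCc1ccccc1)C1SCCCS1
F2 | step 1 | 2-lithio-2-[4-(benzyloxy)-3,5-dimethoxyphenyl]-1,3-dithiane | [Li]C1(SCCCS1)c1cc(OC)c(OCc2ccccc2)c(OC)c1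
F3 | step 1 | {2-[4-(benzyloxy)-3,5-dimethoxyphenyl]-1,3-dithian-2-yl}triethylsilane | CC[Si](CC)(CC)C1(SCCCS1)c1cc(OC)c(OCc2ccccc2)c(OC)c1
F4 | step 1 | [4-(benzyloxy)-3,5-dimethoxyphenyl](triethylsilyl)methanone | CC[Si](CC)(CC)C(=O)c1cc(OC)c(OCc2ccccc2)c(OC)c1
F5 | step 1 | (2R)-3-(benzyloxy)-1-[4-(benzyloxy)-3,5-dimethoxyphenyl]-2-[(triethylsilyl)oxy]propan-1-one | CC[Si](CC)(CC)O[C@H](COCc1ccccc1)C(=O)c1cc(OC)c(OCc2ccccc2)c(OC)c1
F6 | step 2 | disodium 2-methoxy-4-(3-oxidopropyl)phenolate | COc1cc(CCC[O-])ccc1[O-].[Na+].[Na+]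
F7 | step 2 | 4-[3-(benzyloxy)propyl]-2-methoxyphenol | COc1cc(CCCOCc2ccccc2)ccc1O
F8 | step 2 | (2S)-3-(benzyloxy)-1-[4-(benzyloxy)-3,5-dimethoxyphenyl]-2-{4-[3-(benzyloxy)propyl]-2-methoxyphenoxy}propan-1-one | COc1cc(CCCOCc2ccccc2)ccc1O[C@@H](COCc1ccccc1)C(=O)c1cc(OC)c(OCc2ccccc2)c(OC)c1
F0 | step 3 | none | none
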